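**Retrosynthetic overview**
1. The target is reached by acidolysis (tert-butyl ester, TBS ether) of the fully assembled, protected 3-acyl-dihydropyranone.
2. The only ring, the 5,6-dihydro-2H-pyran-2-one (O1, C2 lactone carbonyl, C3 acyl-bearing carbon, C4 enol carbon, C5, C6 methyl-bearing carbon), is cut at O1–C6 and C3–C4 into a side-chain β-keto acid and methyl (S)-3-hydroxybutanoate; forward, Mitsunobu O-alkylation with inversion at C6 and Dieckmann closure run in one flask.
3. Enabling feature: O1–C2(=O)–C3 is the carboxylate oxygen plus the doubly activated methylene of a β-keto acid (an O,C-1,3-dinucleophile); C6–C5–C4 is the carbinol, methylene and ester carbon of a 3-hydroxybutanoate (a 1,3-dielectrophile); the enolised 3-acyl-2,4-dioxo array is the thermodynamic sink of the closure.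
4. Side chain: cross-metathesis then hydrogenation at the chain bond next to the methyl-bearing stereocenter joins an allylated β-silyloxy tert-butyl ester (stereotriad from (S)-2-methylbutanoic acid by Noyori hydrogenation and Fráter–Seebach allylation) with a benzyl β-keto ester made from (R)-β-citronellene.
5. Ring order: one ring only, formed in the penultimate step.

Key step: step 9

Remark on the chemistry: the 3-acyl-4-hydroxy-5,6-dihydro-2H-pyran-2-one is an enolised tricarbonyl system; its tautomers are treated as one compound and drawn as in the target SMILES.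

**Step 1**
Reactants: 1 (2S)-2-methylbutanoic acid; 2 3-tert-butoxy-3-oxopropanoic acid (mono-tert-butyl malonate)
Product: 4 tert-butyl (4S)-4-methyl-3-oxohexanoate, via acyl imidazolide 3 (not isolated)
Conditions: CDI, THF, 20 °C; then 2, MgCl2, Et3N, MeCN, 20 °C; 1 M HCl
Reagents that add atoms: none
Why: Masamune–Brooks decarboxylative Claisen homologation, in which the acyl imidazolide acylates the magnesium enolate of the malonate half-ester and CO2 is lost, under conditions mild enough to carry the α-stereocenter of 1 through unchanged.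

**Step 2**
Reactants: 4 tert-butyl (4S)-4-methyl-3-oxohexanoate
Product: 5 tert-butyl (3S,4S)-3-hydroxy-4-methylhexanoate
Conditions: H2 (10 bar), RuCl2[(R)-BINAP] (0.5 mol %), EtOH, 50 °C
Reagents that add atoms: none
Why: Noyori asymmetric hydrogenation of a β-keto ester, in which the (R)-BINAP ruthenium catalyst should deliver hydrogen to the chelated ketone in the same facial sense that turns acetoacetates into (R)-3-hydroxybutanoates, setting C3 as S under catalyst control, the adjacent methyl/ethyl stereocenter exerting little bias.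

**Step 3**
Reactants: 5 tert-butyl (3S,4S)-3-hydroxy-4-methylhexanoate; 6 allyl bromide
Product: 7 tert-butyl (2R,3R,4S)-3-hydroxy-4-methyl-2-(prop-2-en-1-yl)hexanoate
Conditions: LDA (2.2 equiv), THF, −78 → −20 °C; then 6, DMPU, −78 → −10 °C; aq. NH4Cl
Reagents that add atoms: none
Why: Fráter–Seebach alkylation, in which the lithium-chelated alkoxide–enolate dianion is allylated on the face opposite the C3 substituent, so that C2 should be set as R, anti to the C3 oxygen.

**Step 4**
Reactants: 7 tert-butyl (2R,3R,4S)-3-hydroxy-4-methyl-2-(prop-2-en-1-yl)hexanoate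
Product: 8 tert-butyl (2R,3R,4S)-3-{[tert-butyl(dimethyl)silyl]oxy}-4-methyl-2-(prop-2-en-1-yl)hexanoate
Conditions: TBSOTf, 2,6-lutidine, CH2Cl2, −78 → 0 °C
Reagents that add atoms: tert-butyldimethylsilyl trifluoromethanesulfonate (TBSOTf), CC(C)(C)[Si](C)(C)OS(=O)(=O)C(F)(F)F
Why: Silyl triflate silylation of a hindered secondary alcohol at low temperature, needed because a free hydroxyl would compete in the Mitsunobu stage and invite retro-aldol cleavage under KOtBu in step 9.

**Step 5**
Reactants: 9 (3R)-3,7-dimethylocta-1,6-diene ((R)-β-citronellene)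
Product: 11 (4R)-4-methylhex-5-enal, via epoxide 10 (not isolated)
Conditions: mCPBA (1.0 equiv), CH2Cl2, 0 °C; then H5IO6, THF/Et2O, 0 → 20 °C
Reagents that add atoms: 3-chloroperoxybenzoic acid (mCPBA), O=C(OO)c1cccc(Cl)c1
Why: Chemoselective Prilezhaev epoxidation of the electron-rich trisubstituted alkene (the vinyl group reacts far more slowly) followed by periodic acid cleavage of the epoxide through its diol should give the aldehyde and acetone without touching the stereocenter.

**Step 6**
Reactants: 11 (4R)-4-methylhex-5-enal; 12 benzyl diazoacetate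
Product: 13 benzyl (6R)-6-methyl-3-oxooct-7-enoate
Conditions: SnCl2 (10 mol %), CH2Cl2, 20 °C
Reagents that add atoms: none
Why: Roskamp homologation, in which Lewis-acid-promoted addition of the diazoacetate to the aldehyde and 1,2-hydride shift with loss of N2 should give the β-keto ester directly.

**Step 7**
Reactants: 8 tert-butyl (2R,3R,4S)-3-{[tert-butyl(dimethyl)silyl]oxy}-4-methyl-2-(prop-2-en-1-yl)hexanoate; 13 benzyl (6R)-6-methyl-3-oxooct-7-enoate
Product: 14 11-benzyl 1-tert-butyl (2R,4E,6R)-2-[(1R,2S)-1-{[tert-butyl(dimethyl)silyl]oxy}-2-methylbutyl]-6-methyl-9-oxoundec-4-enedioate (E drawn; an E/Z mixture is acceptable)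
Conditions: 13 (2.5 equiv), second-generation Hoveyda–Grubbs catalyst RuCl2(H2IMes)(=CH-C6H4-2-OiPr) (5 mol %), CH2Cl2, 40 °C, argon sparge
Reagents that add atoms: none
Why: Olefin cross-metathesis between the unhindered terminal alkene of 8 and the allylically branched, slowly homodimerising terminal alkene of 13 (used in excess), driven by loss of ethene, the alkene geometry being irrelevant because the double bond is reduced in step 8.

**Step 8**
Reactants: 14 11-benzyl 1-tert-butyl (2R,4E,6R)-2-[(1R,2S)-1-{[tert-butyl(dimethyl)silyl]oxy}-2-methylbutyl]-6-methyl-9-oxoundec-4-enedioate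
Product: 15 (6S,10R)-11-tert-butoxy-10-[(1R,2S)-1-{[tert-butyl(dimethyl)silyl]oxy}-2-methylbutyl]-6-methyl-3,11-dioxoundecanoic acid
Conditions: H2 (1 atm), 10 % Pd/C, EtOAc, 20 °C; filtered and used at once
Reagents that add atoms: none
Why: Heterogeneous hydrogenation should saturate the disubstituted alkene and hydrogenolyse the benzyl ester in the same operation under neutral conditions, leaving the tert-butyl ester, silyl ether and ketone intact and limiting decarboxylation of the β-keto acid.

**Step 9**
Reactants: 15 (6S,10R)-11-tert-butoxy-10-[(1R,2S)-1-{[tert-butyl(dimethyl)silyl]oxy}-2-methylbutyl]-6-methyl-3,11-dioxoundecanoic acid; 16 methyl (3S)-3-hydroxybutanoate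
Product: 18 tert-butyl (2R,3R,4S)-3-{[tert-butyl(dimethyl)silyl]oxy}-2-{(4S)-7-[(6R)-4-hydroxy-6-methyl-2-oxo-5,6-dihydro-2H-pyran-3-yl]-4-methyl-7-oxoheptyl}-4-methylhexanoate, via Mitsunobu diester 17 (not isolated)
Conditions: 16 (1.5 equiv), PPh3 (1.5 equiv), DIAD (1.5 equiv), toluene, −20 → 0 °C; then KOtBu (5 equiv), THF, 0 → 20 °C; 1 M HCl
Reagents that add atoms: none
Why: PPh3 and DIAD form a betaine that is protonated by the carboxylic acid of 15 (the only strong acid present) and converts the carbinol of 16 into an oxyphosphonium ion, which the β-keto carboxylate oxygen displaces at C6 in an SN2 reaction (Mitsunobu esterification; bond O1–C6), after which KOtBu deprotonates the doubly activated C3 methylene of 17 and the enolate attacks the methyl ester carbon C4 with loss of methoxide (Lacey–Dieckmann condensation; bond C3–C4). The closest known reaction types are the Mitsunobu inversion of 3-hydroxybutanoate esters with acidic O–H pronucleophiles and the alkoxide-mediated Dieckmann cyclisation of β-acyloxy esters of β-keto acids to 3-acyl-tetronic acids and 3-acyl-5,6-dihydro-4-hydroxy-2H-pyran-2-ones. The dihydropyranone ring closes in the second event by 6-exo-trig attack of the C3 enolate on the ester carbonyl, the first event being the intermolecular union of the two fragments. The only new stereocenter, C6, is controlled by the carbinol configuration of 16 through inversion (the 3S alcohol should give the 6R lactone) and is not touched by the condensation. The step needs O- over C-alkylation, substitution over β-elimination and ring closure over E1cB loss of the acyloxy group; the first is secured by the acidity gap between the carboxylic acid and the C3 methylene, the second by the weakly basic, strongly acidic carboxylate partner at low temperature in toluene, and the third because C3 is by far the most acidic site of 17, the only leaving group open to an E1cB path would be an enolate-carboxylate dianion, and the product is withdrawn as its stabilised tricarbonyl enolate.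

**Step 10**
Reactants: 18 tert-butyl (2R,3R,4S)-3-{[tert-butyl(dimethyl)silyl]oxy}-2-{(4S)-7-[(6R)-4-hydroxy-6-methyl-2-oxo-5,6-dihydro-2H-pyran-3-yl]-4-methyl-7-oxoheptyl}-4-methylhexanoate
Product: 19 (2R,3R,4S)-3-hydroxy-2-{(4S)-7-[(6R)-4-hydroxy-6-methyl-2-oxo-5,6-dihydro-2H-pyran-3-yl]-4-methyl-7-oxoheptyl}-4-methylhexanoic acid
Conditions: TFA/H2O (9:1), 0 → 20 °C
Reagents that add atoms: none
Why: Acidolysis should cleave the tert-butyl ester through the tert-butyl cation and the silyl ether by protodesilylation, conditions under which the acidic enolised tricarbonyl lactone and all five stereocenters are expected to be stable.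

**Compound list**
1 | (2S)-2-methylbutanoic acid | CC[C@H](C)C(=O)O | starting material
2 | 3-tert-butoxy-3-oxopropanoic acid (mono-tert-butyl malonate) | CC(C)(C)OC(=O)CC(=O)O | starting material
3 | (2S)-1-(1H-imidazol-1-yl)-2-methylbutan-1-one | CC[C@H](C)C(=O)n1ccnc1 | intermediate
4 | tert-butyl (4S)-4-methyl-3-oxohexanoate | CC[C@H](C)C(=O)CC(=O)OC(C)(C)C | intermediate
5 | tert-butyl (3S,4S)-3-hydroxy-4-methylhexanoate | CC[C@H](C)[C@@H](O)CC(=O)OC(C)(C)C | intermediate
6 | allyl bromide (3-bromoprop-1-ene) | C=CCBr | starting material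
7 | tert-butyl (2R,3R,4S)-3-hydroxy-4-methyl-2-(prop-2-en-1-yl)hexanoate | CC[C@H](C)[C@@H](O)[C@@H](CC=C)C(=O)OC(C)(C)C | intermediate
8 | tert-butyl (2R,3R,4S)-3-{[tert-butyl(dimethyl)silyl]oxy}-4-methyl-2-(prop-2-en-1-yl)hexanoate | CC[C@H](C)[C@@H](O[Si](C)(C)C(C)(C)C)[C@@H](CC=C)C(=O)OC(C)(C)C | intermediate
9 | (3R)-3,7-dimethylocta-1,6-diene ((R)-β-citronellene) | C=C[C@H](C)CCC=C(C)C | starting material
10 | 2,2-dimethyl-3-[(3R)-3-methylpent-4-en-1-yl]oxirane (both epimers at the oxirane carbon) | C=C[C@H](C)CCC1OC1(C)C | intermediate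
11 | (4R)-4-methylhex-5-enal | C=C[C@H](C)CCC=O | intermediate
12 | benzyl diazoacetate | [N-]=[N+]=CC(=O)OCc1ccccc1 | starting material
13 | benzyl (6R)-6-methyl-3-oxooct-7-enoate | C=C[C@H](C)CCC(=O)CC(=O)OCc1ccccc1 | intermediate
14 | 11-benzyl 1-tert-butyl (2R,4E,6R)-2-[(1R,2S)-1-{[tert-butyl(dimethyl)silyl]oxy}-2-methylbutyl]-6-methyl-9-oxoundec-4-enedioate | CC[C@H](C)[C@@H](O[Si](C)(C)C(C)(C)C)[C@@H](C/C=C/[C@H](C)CCC(=O)CC(=O)OCc1ccccc1)C(=O)OC(C)(C)C | intermediate
15 | (6S,10R)-11-tert-butoxy-10-[(1R,2S)-1-{[tert-butyl(dimethyl)silyl]oxy}-2-methylbutyl]-6-methyl-3,11-dioxoundecanoic acid | CC[C@H](C)[C@@H](O[Si](C)(C)C(C)(C)C)[C@@H](CCC[C@H](C)CCC(=O)CC(=O)O)C(=O)OC(C)(C)C | intermediate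
16 | methyl (3S)-3-hydroxybutanoate | C[C@H](O)CC(=O)OC | starting material
17 | 1-tert-butyl 11-[(2R)-4-methoxy-4-oxobutan-2-yl] (2R,6S)-2-[(1R,2S)-1-{[tert-butyl(dimethyl)silyl]oxy}-2-methylbutyl]-6-methyl-9-oxoundecanedioate | CC[C@H](C)[C@@H](O[Si](C)(C)C(C)(C)C)[C@@H](CCC[C@H](C)CCC(=O)CC(=O)O[C@H](C)CC(=O)OC)C(=O)OC(C)(C)C | intermediate
18 | tert-butyl (2R,3R,4S)-3-{[tert-butyl(dimethyl)silyl]oxy}-2-{(4S)-7-[(6R)-4-hydroxy-6-methyl-2-oxo-5,6-dihydro-2H-pyran-3-yl]-4-methyl-7-oxoheptyl}-4-methylhexanoate | CC[C@H](C)[C@@H](O[Si](C)(C)C(C)(C)C)[C@@H](CCC[C@H](C)CCC(=O)C1=C(O)C[C@@H](C)OC1=O)C(=O)OC(C)(C)C | intermediate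
19 | (2R,3R,4S)-3-hydroxy-2-{(4S)-7-[(6R)-4-hydroxy-6-methyl-2-oxo-5,6-dihydro-2H-pyran-3-yl]-4-methyl-7-oxoheptyl}-4-methylhexanoic acid | CC[C@H](C)[C@@H](O)[C@@H](CCC[C@H](C)CCC(=O)C1=C(O)C[C@@H](C)OC1=O)C(=O)O | target

**Step count and risks**
Total step count: 10. Longest linear sequence: 8 steps (steps 1, 2, 3, 4, 7, 8, 9, 10); steps 5 and 6 make the second fragment.

Steps most likely to fail:

Step 9. What may go wrong: β-elimination of the activated hydroxy ester to the crotonate and decarboxylation of the β-keto acid may outrun O-alkylation; partial carboxyl activation may give ester with retention and so erode the configuration at C6; E1cB loss of the acyloxy group may compete with the Claisen closure. Fallback, setting out from 14 and coming back at 18: the ester bond is made by acyl transfer instead of O-alkylation, so that the free β-keto acid is never formed. Benzyl β-keto ester 14 is heated in toluene at 110 °C with an excess of commercially available methyl (3R)-3-hydroxybutanoate (C[C@@H](O)CC(=O)OC) and catalytic DMAP (transesterification of a β-keto ester through its acylketene, the carbinol configuration being retained) to give the unsaturated diester 1-tert-butyl 11-[(2R)-4-methoxy-4-oxobutan-2-yl] (2R,4E,6R)-2-[(1R,2S)-1-{[tert-butyl(dimethyl)silyl]oxy}-2-methylbutyl]-6-methyl-9-oxoundec-4-enedioate F1. Hydrogenation (H2, Pd/C, EtOAc) should then give 17, now isolated, and KOtBu in THF closes the ring to 18 as in the second stage of step 9.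

Step 7. What may go wrong: unproductive homodimerisation of the partners and sequestration of the ruthenium carbene by the chelating β-keto ester may leave conversion to the cross product low. Fallback, setting out from 8 and 9 and coming back at 14: the union is made at the hydrocarbon level and the oxygen functions are added afterwards. Alkene 8 is cross-metathesised with an excess of diene 9 itself (same catalyst; the trisubstituted alkene of 9 is inert and no chelating group is present) to give tert-butyl (2R,3R,4S)-3-{[tert-butyl(dimethyl)silyl]oxy}-2-[(2E,4R)-4,8-dimethylnona-2,7-dien-1-yl]-4-methylhexanoate F2. mCPBA should epoxidise the trisubstituted alkene in preference to the trans-disubstituted one, giving tert-butyl (2R,3R,4S)-3-{[tert-butyl(dimethyl)silyl]oxy}-2-[(2E,4R)-6-(3,3-dimethyloxiran-2-yl)-4-methylhex-2-en-1-yl]-4-methylhexanoate F3. Periodic acid cleavage gives tert-butyl (2R,3R,4S)-3-{[tert-butyl(dimethyl)silyl]oxy}-4-methyl-2-[(2E,4R)-4-methyl-7-oxohept-2-en-1-yl]hexanoate F4, and Roskamp homologation of this aldehyde with 12 and SnCl2 gives 14.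

Step 5. What may go wrong: the volatile, unhindered aldehyde may be lost on isolation and may oxidise or self-condense on standing. Fallback, setting out from 9 and coming back at 13 (step 6 is bypassed): the aldehyde is never isolated and the chain is extended from the acid oxidation level. After epoxidation and cleavage as in step 5, the crude solution of 11 is oxidised in the same flask (NaClO2, NaH2PO4, 2-methylbut-2-ene, tBuOH/H2O; Pinnick oxidation) to the non-volatile (4R)-4-methylhex-5-enoic acid F5, which is purified by acid–base extraction. Activation with CDI gives (4R)-1-(1H-imidazol-1-yl)-4-methylhex-5-en-1-one F6, which is homologated with mono-benzyl malonate (O=C(O)CC(=O)OCc1ccccc1), MgCl2 and Et3N (Masamune–Brooks decarboxylative Claisen) to 13.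

**Further compounds**
F1 | step 9 | 1-tert-butyl 11-[(2R)-4-methoxy-4-oxobutan-2-yl] (2R,4E,6R)-2-[(1R,2S)-1-{[tert-butyl(dimethyl)silyl]oxy}-2-methylbutyl]-6-methyl-9-oxoundec-4-enedioate | CC[C@H](C)[C@@H](O[Si](C)(C)C(C)(C)C)[C@@H](C/C=C/[C@H](C)CCC(=O)CC(=O)O[C@H](C)CC(=O)OC)C(=O)OC(C)(C)C
F2 | step 7 | tert-butyl (2R,3R,4S)-3-{[tert-butyl(dimethyl)silyl]oxy}-2-[(2E,4R)-4,8-dimethylnona-2,7-dien-1-yl]-4-methylhexanoate | CC[C@H](C)[C@@H](O[Si](C)(C)C(C)(C)C)[C@@H](C/C=C/[C@H](C)CCC=C(C)C)C(=O)OC(C)(C)C
F3 | step 7 | tert-butyl (2R,3R,4S)-3-{[tert-butyl(dimethyl)silyl]oxy}-2-[(2E,4R)-6-(3,3-dimethyloxiran-2-yl)-4-methylhex-2-en-1-yl]-4-methylhexanoate | CC[C@H](C)[C@@H](O[Si](C)(C)C(C)(C)C)[C@@H](C/C=C/[C@H](C)CCC1OC1(C)C)C(=O)OC(C)(C)C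
F4 | step 7 | tert-butyl (2R,3R,4S)-3-{[tert-butyl(dimethyl)silyl]oxy}-4-methyl-2-[(2E,4R)-4-methyl-7-oxohept-2-en-1-yl]hexanoate | CC[C@H](C)[C@@H](O[Si](C)(C)C(C)(C)C)[C@@H](C/C=C/[C@H](C)CCC=O)C(=O)OC(C)(C)C
F5 | step 5 | (4R)-4-methylhex-5-enoic acid | C=C[C@H](C)CCC(=O)O
F6 | step 5 | (4R)-1-(1H-imidazol-1-yl)-4-methylhex-5-en-1-one | C=C[C@H](C)CCC(=O)n1ccnc1
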